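Take the constants from the readings, as hourly rates. Starting material goes to target and target to over-reaction product, both with reagent.

| flask | starting material | reagent | second substrate | third substrate | protic impurity | remark | time |
|---|---|---|---|---|---|---|---|
| cedar | 0.30 M | 0.75 M | 0.15 M | 0.60 M | 0.0075 M | run made earlier |  |
| elm | 0.30 M | 0.75 M | 0.15 M | 0.60 M | 0.011 M | run made earlier |  |
| zeta | 0.30 M | 0.750 M | 0.150 M | 0.600 M | 0.0150 M |  | 40 h |
| gamma | 0.30 M | 0.750 M | 0.150 M | 0.600 M | 0.0150 M |  | 60 h |

| run | time / h | target / % | over-reaction product / % | starting material / % |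
|---|---|---|---|---|
| cedar | 1.50 | 11.8 | 0.8 | 87.4 |
| cedar | 5.00 | 24.9 | 6.1 | 69.0 |
| cedar | 8.00 | 32.4 | 10.1 | 57.1 |
| cedar | 12.0 | 35.6 | 16.0 | 46.7 |
| cedar | 20.0 | 39.4 | 24.6 | 35.1 |
| cedar | 25.0 | 38.5 | 31.6 | 28.3 |
| elm | 4.00 | 22.7 | 5.3 | 71.6 |
| elm | 8.00 | 33.3 | 10.6 | 54.5 |
| elm | 12.0 | 36.7 | 16.6 | 45.8 |
| elm | 15.0 | 37.8 | 19.8 | 40.7 |
| elm | 20.0 | 37.5 | 26.1 | 34.7 |
| elm | 25.0 | 38.7 | 30.5 | 31.2 |

(each reading ± 1 percentage point)

- which of these there is most of at the end, counted by the starting material in it, zeta (over-reaction product / starting material / target)
- which of these there is most of at the end, counted by the starting material in it, gamma (over-reaction product / starting material / target)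
- how much there is at the end of the one of these that leads, in percent of the starting material charged: zeta
- how much there is at the end of the one of these that leads, in percent of the starting material charged: gamma



Cedar and elm differ in protic impurity yet read alike within the scatter, so I pool them late on. Define the exposure θ as ln(charged/left) of starting material; its hourly rate is the pseudo-first-order constant. In cedar that rate starts at

r_start = 0.0898 h⁻¹

and between 12.0 h and 25.0 h it has slowed to

r_late = 0.0340 h⁻¹,

a factor of 2.64. Taking that slowing as steady gives

s = 0.0547 h⁻¹

θ = (r_start/s)(1 − e^(−st)): 1.46 for zeta, 1.58 for gamma.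

The lead of target over over-reaction product shrinks as θ grows:

θ = 1.05: lead 13 percentage points

θ = 1.21: lead 7.6 points

θ* = 1.43

This θ* is the handover exposure, the exposure at which over-reaction product overtakes target, read from the scatter-laden runs. By my reckoning zeta barely passes it and gamma clearly does. Taking the three species as adding up to the charge, I reckon over-reaction product leads with 38.8% in zeta and 42.3% in gamma.

The forecast also names over-reaction product in both flasks, but higher than mine, at 41% and 48%, and calls zeta “a close call”. The flasks give over-reaction product leading in both, at 42.1% in zeta and 49.3% in gamma.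

    starting material + reagent → target (k = 0.130 M⁻¹ h⁻¹)
    third substrate + reagent → third product (k = 0.0220 M⁻¹ h⁻¹)
    second substrate + reagent → second product (k = 0.400 M⁻¹ h⁻¹)
    reagent + target → over-reaction product (k = 0.120 M⁻¹ h⁻¹)
    second substrate + protic impurity → quenched substrate (k = 1.70 M⁻¹ h⁻¹)

Zeta reached θ = 1.50 and gamma 1.73, both above θ*, though gamma went further than my reckoning. Gamma's over-reaction product stands 7.2 points above zeta's because of its longer time: the same charge gives 42.1% at 40 h and 49.3% at 60 h. A flask like gamma with 0.45 M of reagent reached θ = 0.834, below θ*, and its over-reaction product stayed at 19.2%, behind target at 37.4%.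

The data are calculated on assumed constants, and the scatter is random.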